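## Retrosynthetic overview
1. Target ⇒ 15-iodo-8,14-epoxylabdan-13-ol. A Zn-induced β-elimination opens the oxepane and gives the C14=C15 vinyl group and the free C8–OH in one stroke.
2. Iodide ⇒ 13,15-diol ⇒ tetracyclic bromo carbonate (trans-decalin, oxepane and six-membered cyclic carbonate).
3. Key disconnection: C4–C5, C9–C10, O–C8 and O–C13 of that tetracycle are cut together ⇒ one acyclic epoxy-triene tert-butyl carbonate. Forward ring order is A, B, oxepane, cyclic carbonate, started by a chiral Br+ carrier at the terminal alkene.
4. Oxygen relay: the epoxide O ends as the C8 hydroxyl and the Boc C=O oxygen ends as the C13 hydroxyl, with inversion at C13. C13 therefore comes from a Sharpless epoxide, not from a vinyl-metal addition.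
5. Epoxy carbonate ⇒ all-E-geranylgeraniol (asymmetric epoxidation, then Boc2O).

Assumption: all-E-geranylgeraniol (annatto-derived bulk terpene alcohol) counts as the cheap commercial C20 feedstock; labdane numbering is used for all cyclised compounds (geranylgeraniol C1, C2, C3, C7, C14 = labdane C15, C14, C13, C8, C3); the antipode of the BINOL-derived Lewis base that brominates the C3 Re face is written as (S) and must be confirmed in one test run, since both BINOL antipodes are commercial.

## Route

Step 1
Reactants: 1 (2E,6E,10E)-geranylgeraniol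
Product: 2 (2S,3S)-2,3-epoxygeranylgeraniol
Conditions: Ti(OiPr)4 (10 mol %), L-(+)-DET (12 mol %), TBHP (decane, 1.5 equiv), 4 Å MS, CH2Cl2, −20 °C
Reagents that add atoms: tert-butyl hydroperoxide, CC(C)(C)OO
Why: Katsuki–Sharpless asymmetric epoxidation; the Ti–tartrate complex binds the allylic alcohol, so only the C2=C3 alkene reacts, and L-(+)-tartrate gives the (2S,3S)-epoxide (about 93–95 % ee, as for geraniol), which fixes C14 and, after the later inversion, C13.

Step 2
Reactants: 2 (2S,3S)-2,3-epoxygeranylgeraniol
Product: 3 tert-butyl (2S,3S)-2,3-epoxygeranylgeranyl carbonate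
Conditions: Boc2O (1.5 equiv), N-methylimidazole (1.0 equiv), PhMe, 0 °C → rt
Reagents that add atoms: di-tert-butyl dicarbonate, CC(C)(C)OC(=O)OC(=O)OC(C)(C)C
Why: Nucleophile-catalysed O-acylation of the only hydroxyl group under non-acidic conditions leaves the epoxide, its two stereocentres and the three alkenes untouched.

Step 3
Reactants: 3 tert-butyl (2S,3S)-2,3-epoxygeranylgeranyl carbonate
Product: 6 (3R,5S,8S,9S,10R,13R,14S)-3-bromo-8,14-epoxylabdane-13,15-diyl carbonate, via epoxonium ion 4 (not isolated), via tert-butoxydioxanylium ion 5 (not isolated)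
Conditions: NBS (1.1 equiv), (S)-3,3′-diaryl-BINOL thiophosphoramide Lewis base (20 mol %), 4 Å MS, PhMe/CH2Cl2 1:1, −78 → −40 °C
Reagents that add atoms: N-bromosuccinimide, O=C1CCC(=O)N1Br
Why: Proposed new method: the P=S Lewis base takes Br+ from NBS and its bulky chiral ion pair delivers it to the least hindered terminal alkene on the C3 Re face (sets 3R); the bromiranium ion is opened at C4 by the C5=C10 alkene, and C10 is then attacked by the C9=C8 alkene, through a chair–chair all-anti (Stork–Eschenmoser) array, so the two E-alkenes give equatorial Br, the trans ring fusion (5S,10R) and the equatorial side chain (9S); the C8 cation is captured equatorially (8S) by the epoxide oxygen through a six-membered transition state to give 4, whose tertiary, more cationic C13 is attacked from the rear by the Boc carbonyl oxygen (six-membered ring, inversion 13S → 13R, C14 untouched) to give 5, which loses isobutene to the succinimide anion so that no acid builds up; the closest known reaction types are Lewis-base-catalysed enantioselective bromonium polyene cyclisation of geranyl- and homogeranylarenes and endo-selective epoxide-opening cascades (bromonium- or Lewis-acid-started) that end on a tert-butyl carbonate, and what is new is their fusion in one all-aliphatic chain.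

Step 4
Reactants: 6 (3R,5S,8S,9S,10R,13R,14S)-3-bromo-8,14-epoxylabdane-13,15-diyl carbonate
Product: 7 (3R,5S,8S,9S,10R,13R,14S)-3-bromo-8,14-epoxylabdane-13,15-diol
Conditions: K2CO3 (0.2 equiv), MeOH, rt
Reagents that add atoms: none
Why: Base-catalysed transesterification (methanolysis) of the cyclic carbonate breaks only acyl C–O bonds, so no stereocentre is touched, and the equatorial neopentyl C3 bromide has no anti-periplanar hydrogen and is inert to SN2.

Step 5
Reactants: 7 (3R,5S,8S,9S,10R,13R,14S)-3-bromo-8,14-epoxylabdane-13,15-diol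
Product: 9 (3R,5S,8S,9S,10R,13R)-3-bromolabd-14-ene-8,13-diol (target), via primary iodide 8 (not isolated)
Conditions: PPh3, imidazole, I2, THF, 0 °C → rt; then activated Zn dust, EtOH, 65 °C
Reagents that add atoms: iodine, II (its atom is present only in 8 and leaves again as zinc iodide; from 7 to 9 nothing but H is added)
Why: Appel iodination takes only the primary alcohol, and zinc insertion into C15–I triggers a Boord-type (Vasella-like) β-alkoxide elimination that breaks C14–O, which creates the vinyl group and frees O8 as the equatorial C8 alcohol without touching C8 or C13, while the unactivated secondary C3–Br is not reduced by Zn/EtOH and imidazole buffers the zinc iodide.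

## Compound list
1 | (2E,6E,10E)-geranylgeraniol | CC(C)=CCC/C(C)=C/CC/C(C)=C/CC/C(C)=C/CO | starting material
2 | (2S,3S)-2,3-epoxygeranylgeraniol | OC[C@@H]1O[C@@]1(C)CC/C=C(\C)CC/C=C(\C)CCC=C(C)C | intermediate
3 | tert-butyl (2S,3S)-2,3-epoxygeranylgeranyl carbonate | CC(C)(C)OC(=O)OC[C@@H]1O[C@@]1(C)CC/C=C(\C)CC/C=C(\C)CCC=C(C)C | intermediate
4 | epoxonium ion: bromo-trans-decalin (3R,5S,8S,9S,10R) whose O+ is bonded to C8, C13 (S) and C14 (S), with C15 still carrying OBoc | CC(C)(C)OC(=O)OC[C@@H]1[O+]2[C@@]1(C)CC[C@@H]3[C@]2(C)CC[C@@H]4C(C)(C)[C@H](Br)CC[C@@]34C | intermediate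
5 | 2-tert-butoxy-1,3-dioxan-2-ylium ion: oxepane closed, C13 inverted to R | CC(C)(C)O[C+]1OC[C@@H]2O[C@@]3(C)CC[C@@H]4C(C)(C)[C@H](Br)CC[C@@]4(C)[C@@H]3CC[C@@]2(C)O1 | intermediate
6 | (3R,5S,8S,9S,10R,13R,14S)-3-bromo-8,14-epoxylabdane-13,15-diyl carbonate | O=C1OC[C@@H]2O[C@@]3(C)CC[C@@H]4C(C)(C)[C@H](Br)CC[C@@]4(C)[C@@H]3CC[C@@]2(C)O1 | intermediate
7 | (3R,5S,8S,9S,10R,13R,14S)-3-bromo-8,14-epoxylabdane-13,15-diol | OC[C@@H]1O[C@@]2(C)CC[C@@H]3C(C)(C)[C@H](Br)CC[C@@]3(C)[C@@H]2CC[C@@]1(C)O | intermediate
8 | (3R,5S,8S,9S,10R,13R,14R)-3-bromo-8,14-epoxy-15-iodolabdan-13-ol (C14 is unchanged in space; the descriptor changes because of iodine) | IC[C@@H]1O[C@@]2(C)CC[C@@H]3C(C)(C)[C@H](Br)CC[C@@]3(C)[C@@H]2CC[C@@]1(C)O | intermediate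
9 | (3R,5S,8S,9S,10R,13R)-3-bromolabd-14-ene-8,13-diol | C=C[C@](C)(O)CC[C@H]1[C@]2(C)CC[C@@H](Br)C(C)(C)[C@H]2CC[C@]1(C)O | target

## Totals
- Total step count: 5
- Longest linear sequence: 5

## Steps most likely to fail

**Step 3 (highest risk).**
- The face selectivity of Br+ transfer is unproven on an all-aliphatic chain.
- An internal alkene may be brominated, and a proton may be lost after ring A or B in the apolar medium. A yield of 20–35 % would be a good result.
- Wrong-face bromination gives a diastereomer, not the enantiomer, because C13 and C14 come from the enantioenriched epoxide. Chromatography of 6 therefore raises its optical purity above that of 2.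
- In the wanted series, C14 of the epoxonium ion sits anti to the axial C8 methyl. In the wrong series it sits syn, so that series should leak more to elimination products.
- Fallback: give up reagent control and use the two Sharpless centres as a built-in resolving handle. Setting out from 3, NBS in hexafluoroisopropanol over 4 Å MS at 0 °C drives the same cascade without a chiral carrier. This strongly ionising, non-nucleophilic medium is known to carry bromonium-started cascades through to a Boc terminator. It gives 6 together with the (3S,5R,8R,9R,10S,13R,14S)-diastereomer of the bromo carbonate F1 in roughly equal amounts. The two are separated on silica or by crystallisation, and the route is rejoined at 6 at the cost of half the material.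

**Step 5.**
- The organozinc may be protonated before it eliminates, insertion may be sluggish, or ZnI2 may ionise the tertiary allylic alcohol.
- Fallback: replace the halide/metal-insertion fragmentation by a Julia-type reductive elimination. Setting out from 7, PhSSPh/PBu3 converts the primary alcohol into the 15-phenylsulfanyl ether-alcohol F2. H2O2 with ammonium molybdate oxidises it to the 15-phenylsulfonyl ether-alcohol F3. Na(Hg)/Na2HPO4 in MeOH/THF at −20 °C then expels the C14 alkoxide and sulfinate under buffered, Lewis-acid-free conditions, which comes back to the route at 9.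

**Step 2.**
- The Boc carbonate of an epoxy alcohol is acid-labile on silica, symmetric carbonate may form, and the Boc carbonyl is only a moderate terminator for step 3.
- Fallback: change the terminating group. Setting out from 2, Me2NCOCl/pyridine/DMAP gives (2S,3S)-2,3-epoxygeranylgeranyl N,N-dimethylcarbamate F4, whose more nucleophilic carbonyl oxygen closes the cascade under the step 3 conditions. This forms the cyclic 2-(dimethyliminio)-1,3-dioxane ion F5. Aqueous NaHCO3 work-up hydrolyses it to the cyclic carbonate, so the route is rejoined at 6.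

## Further compounds
F1 | step 3 | (3S,5R,8R,9R,10S,13R,14S)-3-bromo-8,14-epoxylabdane-13,15-diyl carbonate | O=C1OC[C@@H]2O[C@]3(C)CC[C@H]4C(C)(C)[C@@H](Br)CC[C@]4(C)[C@H]3CC[C@@]2(C)O1
F2 | step 5 | (3R,5S,8S,9S,10R,13R,14R)-3-bromo-8,14-epoxy-15-(phenylsulfanyl)labdan-13-ol | c1ccccc1SC[C@@H]2O[C@@]3(C)CC[C@@H]4C(C)(C)[C@H](Br)CC[C@@]4(C)[C@@H]3CC[C@@]2(C)O
F3 | step 5 | (3R,5S,8S,9S,10R,13R,14R)-3-bromo-8,14-epoxy-15-(phenylsulfonyl)labdan-13-ol | O=S(=O)(c1ccccc1)C[C@@H]2O[C@@]3(C)CC[C@@H]4C(C)(C)[C@H](Br)CC[C@@]4(C)[C@@H]3CC[C@@]2(C)O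
F4 | step 2 | (2S,3S)-2,3-epoxygeranylgeranyl N,N-dimethylcarbamate | CN(C)C(=O)OC[C@@H]1O[C@@]1(C)CC/C=C(\C)CC/C=C(\C)CCC=C(C)C
F5 | step 2 | (3R,5S,8S,9S,10R,13R,14S)-3-bromo-8,14-epoxylabdane-13,15-diyl 2-(dimethyliminio)-1,3-dioxane ion | C[N+](C)=C1OC[C@@H]2O[C@@]3(C)CC[C@@H]4C(C)(C)[C@H](Br)CC[C@@]4(C)[C@@H]3CC[C@@]2(C)O1
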